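## The problem

Target 20 is an unsymmetrical dicoumarin ether. A 6,7-dihydroxycoumarin (benzo ring B, pyranone ring D) is bonded through its C5 oxygen to C6 of a 7-hydroxycoumarin (benzo ring A, pyranone ring C). The difficult bond is the diaryl ether: on ring B its oxygen sits between the ring-fusion carbon C4a and the C6 oxygen, and on ring A it sits beside the C7 hydroxyl. A direct C–O coupling would have to join a di-ortho-substituted, weakly nucleophilic phenol to an electron-rich, ortho-oxygenated aryl halide, which is the worst case for Ullmann-type coupling and is closed to SNAr. There is no stereocentre, so the control problem is purely regiochemical: which of three adjacent oxygens on ring B carries the aryl group, and where ether oxygen, hydroxyl and lactone oxygen sit on ring A. The sensitive groups are the two coumarin lactones (opened by hydroxide or alkoxide, electrophilic at C4, reducible at C3–C4) and the ring B catechol, which oxidises easily and is best kept as its dimethyl ether until the last step. Ring B cannot come from a symmetrical tetra-oxygenated benzene, because its three adjacent oxygens could not be told apart later; the C5 oxygen must be distinct from the outset. The enabling feature is ring A: oxygens on C7 and C8a are meta to each other, the ether oxygen is on C6, and C4 is attached to C4a ortho to the C8a oxygen. This is the pattern of a 5-aryloxy-2,4-dihydroxybenzoyl unit, which is what a 4-aryloxyacetoacetate-derived 1-methoxy-1,3-bis(silyloxy)diene gives with a propiolic acid derivative after loss of methanol.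

## Retrosynthesis

**20 to 19.** The two O–CH3 bonds on ring B are cut last. Methyl is preferred to benzyl or silyl because both methyl groups are already present in aldehyde 1 and survive LiN(iPr)2, BCl3 at low temperature, Et3SiH with Pd/C, and a Wittig reaction above 200 °C. The 7-hydroxyl of ring A needs no protection. The forward step must cleave two aryl methyl ethers while leaving two lactones and the diaryl ether intact, which BBr3 does.

**19 to 16 to 15.** Ring C is cut at C3–C4 and O1–C2, giving salicylaldehyde 16 and a two-carbon ylide. Wittig olefination with lactonisation is preferred to a Pechmann or Perkin closure because it is neutral, can only engage the hydroxyl ortho to the formyl group, and leaves ring D alone. Aldehyde 16 is traced to S-ethyl thioester 15. C4 enters at the acid oxidation level because the alkyne of the key step needs an acyl activating group. A thioester is chosen because it can be reduced to the aldehyde with Et3SiH and Pd/C, with no hydride reagent that would attack the ring D lactone. The forward steps must spare the C3–C4 bond of ring D and close the lactone on the 2-hydroxyl.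

**15 to 11 and 13 (key disconnection).** Ring A is cut at C5–C6 and C4a–C8a, giving diene 11 and alkyne 13. The competing cut, at the C6–O ether bond, leads back to the hindered coupling described above. With the ring A cut, the ether oxygen is already attached to an sp2 CH of an open chain that began as an sp3 CH2, so the diaryl ether is never formed by arylation. The precursor has one ring fewer and no ring A substitution pattern to set up. The forward reaction must be regioselective (thioester carbon next to the C8a oxygen) and must aromatise by loss of methanol only.

**13 to 12.** The C–S bond is cut to propiolic acid 12 and ethanethiol, a single coupling step.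

**11 to 10 to 9 to 7 and 8.** The two O–Si bonds are removed in turn, giving silyl enol ether 10 and then β-ketoester 9. Ketoester 9 is cut at the O–CH2 bond to phenol 7 and methyl 4-chloroacetoacetate 8. SN2 at a primary, carbonyl-activated carbon is far less sensitive to the two ortho substituents of 7 than any arylation would be. The forward steps need O-alkylation without self-condensation of 8, and diene formation without damage to the coumarin.

**7 to 6 to 4 to 2 to 1.** The isopropyl ether of 6 is cleaved to give 7. Ring D of 6 is cut at O1–C8a, an oxidative C–O bond formation onto an arene C–H, giving E-cinnamic acid 4. The C3–C4 double bond of 4 is cut to aldehyde 2 and malonic acid, and 2 is the isopropyl ether of commercial 1. This order is chosen because in 1 the oxygen destined to be C5–O is already a free hydroxyl while the other two are methyl ethers. The only open position ortho to the side chain is the one that must receive the lactone oxygen, so the substrate fixes the regiochemistry. A route through a symmetrical trimethoxyphenol would give the fully methylated coumarin, whose C5 ether cannot be cleaved selectively. The hydroxyl of 1 must be capped first; otherwise the acrylic acid chain would lactonise onto it and give the wrong coumarin.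

## Roads not taken

**Alternative 1:** Both O1–C8a bonds are cut, so rings C and D open to two E-acrylic acid arms on a preformed diaryl ether, bis-acid A1. In the forward step, riboflavin under blue light and oxygen would isomerise each arm to Z and join each carboxylate oxygen to its ortho carbon, giving trimethyl ether A2, which would be demethylated as in step 12.
- Merits: it is by far the shortest plan, about five steps against twelve. The diaryl ether can be made by SNAr next to a formyl group, where the hindrance matters little. No protecting group is needed for the C5 oxygen.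
- Weak points: the ring A arm has two free ortho carbons, and only closure para to the ether oxygen gives A2. Two oxidative closures must succeed in one molecule, and the oxidation will sit on the more electron-rich ring, so one closure is inherently slower and mono-lactones may accumulate.
- Comparison: this road is better in step count and convergence. The chosen plan uses the same photochemical lactonisation only once (step 3), on a substrate with a single free ortho position, and fixes the ring A pattern by a cycloaddition whose regiochemistry follows from the diene.

**Alternative 2:** Ring A is cut at C8–C8a inside pyranone A3. Sodium ethoxide would open the pyranone, and the freed methyl ketone enolate would close on an ester to give ethyl resorcylate A4.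
- Merits: it shares phenol 7 and the idea of introducing the ether by alkylation, here with a simple α-haloketone that is more reliable than step 5. It needs no moisture-sensitive diene, no amide base and no strictly anhydrous thermal step.
- Weak points: ethoxide also opens the ring D coumarin, and the ring-opened cinnamate can isomerise to the E form, which does not re-close. Assembling A3 from an unsymmetrical ketone raises its own regiochemical question. A4 is an O-ethyl ester, and taking it to aldehyde 16 needs hydride reduction and re-oxidation in the presence of a lactone.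
- Comparison: up to ring formation this road uses sturdier reagents. The chosen plan offers neutral, non-nucleophilic ring formation and a thioester that is one mild step from the aldehyde.

**Alternative 3:** Ring B is built instead of ring A, with cuts at C5–C6 and C8–C8a. The ether oxygen comes from the ready-made phenol 6-hydroxy-7-methoxy-2H-chromen-2-one A5, which is converted to the aryloxy(methylsulfonyl)methylene malonate A6. ZnCl2 would promote addition of silyl enol ether A7 with loss of methanesulfinate, and sodium ethoxide would then close the ring to benzoate A8.
- Merits: A5 already contains rings A and C, so the four steps leading to 7 disappear. In starting-material economy this road is better.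
- Weak points: the C–C bond must form at a fully substituted push–pull carbon where aryloxide competes with methanesulfinate as leaving group, and loss of aryloxide would erase the ether. A7 must react at its congested methoxy-bearing carbon. Ethoxide again meets a coumarin. A8 is a hexasubstituted benzene whose flanked ester still has to be turned into ring D.
- Comparison: the chosen plan has a ring-forming step with close precedent, under neutral conditions, and a product (15) that leads to the second pyranone in two steps.

Key step: step 9

Assumption: 10 is drawn as its Z isomer, 11 as its 1Z,3Z isomer and 14 as the racemic cis adduct derived from it; all these geometries are erased in step 9, so isomer mixtures would serve equally.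

## Route

Step 1
Reactants: 1 2-hydroxy-3,4-dimethoxybenzaldehyde
Product: 2 3,4-dimethoxy-2-(propan-2-yloxy)benzaldehyde
Conditions: 2-bromopropane, K2CO3, DMF, 70 °C
Reagents that add atoms: 2-bromopropane, CC(C)Br
Why: Williamson ether synthesis, routine for chelated ortho-hydroxybenzaldehydes in warm DMF; isopropyl is chosen because it has no benzylic C–H for the photochemical step and can be removed later by BCl3 without hydrogenation.

Step 2
Reactants: 2 3,4-dimethoxy-2-(propan-2-yloxy)benzaldehyde
Product: 4 (2E)-3-[3,4-dimethoxy-2-(propan-2-yloxy)phenyl]prop-2-enoic acid, via arylidenemalonic acid 3 (not isolated)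
Conditions: malonic acid, pyridine, piperidine (cat.), 100 °C
Reagents that add atoms: malonic acid, OC(=O)CC(=O)O
Why: Knoevenagel–Doebner condensation; condensation to 3 and decarboxylation in pyridine should give the E acid under thermodynamic control, and the capped ortho oxygen cannot lactonise.

Step 3
Reactants: 4 (2E)-3-[3,4-dimethoxy-2-(propan-2-yloxy)phenyl]prop-2-enoic acid
Product: 6 6,7-dimethoxy-5-(propan-2-yloxy)-2H-chromen-2-one, via (Z)-cinnamic acid 5 (not isolated)
Conditions: (−)-riboflavin (5 mol %), O2 (1 atm), MeCN/MeOH 1:1, 402 nm LED, rt
Reagents that add atoms: none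
Why: Flavin-photocatalysed oxidative lactonisation of cinnamic acids: energy transfer from excited riboflavin isomerises 4 to 5, single-electron oxidation lets the carboxylate oxygen bond to the ortho arene carbon, and O2 reoxidises the flavin and rearomatises the ring. The only free ortho position is the future C8a, so the substrate fixes the regiochemistry.

Step 4
Reactants: 6 6,7-dimethoxy-5-(propan-2-yloxy)-2H-chromen-2-one
Product: 7 5-hydroxy-6,7-dimethoxy-2H-chromen-2-one
Conditions: BCl3, CH2Cl2, −78 → 0 °C; then H2O
Reagents that add atoms: none
Why: Lewis acid dealkylation; BCl3 cleaves secondary alkyl aryl ethers by an ion-pair pathway at temperatures where aryl methyl ethers and the lactone are untouched, a selectivity well established for isopropyl/methyl ether pairs.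

Step 5
Reactants: 7 5-hydroxy-6,7-dimethoxy-2H-chromen-2-one; 8 methyl 4-chloro-3-oxobutanoate
Product: 9 methyl 4-[(6,7-dimethoxy-2-oxo-2H-chromen-5-yl)oxy]-3-oxobutanoate
Conditions: NaH (2.2 equiv), THF/DMF, 0 °C → rt; then 1 M HCl
Reagents that add atoms: none
Why: Williamson-type O-alkylation of the sodium phenoxide at the primary, ketone-activated C–Cl carbon, the standard entry to 4-aryloxyacetoacetates; the second equivalent of NaH holds 8 and the product as enolates and so suppresses self-condensation.

Step 6
Reactants: 9 methyl 4-[(6,7-dimethoxy-2-oxo-2H-chromen-5-yl)oxy]-3-oxobutanoate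
Product: 10 methyl (2Z)-4-[(6,7-dimethoxy-2-oxo-2H-chromen-5-yl)oxy]-3-[(trimethylsilyl)oxy]but-2-enoate
Conditions: TMSCl, Et3N, toluene, rt
Reagents that add atoms: chlorotrimethylsilane, C[Si](C)(C)Cl
Why: Amine-mediated O-silylation of the enolised β-ketoester, the first stage of the standard two-stage preparation of 1,3-bis(silyloxy)dienes; the coumarin is inert to these reagents.

Step 7
Reactants: 10 methyl (2Z)-4-[(6,7-dimethoxy-2-oxo-2H-chromen-5-yl)oxy]-3-[(trimethylsilyl)oxy]but-2-enoate
Product: 11 5-{[(1Z,3Z)-4-methoxy-2,4-bis(trimethylsilyloxy)buta-1,3-dien-1-yl]oxy}-6,7-dimethoxy-2H-chromen-2-one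
Conditions: LiN(iPr)2, THF, −78 °C; TMSCl, −78 → 0 °C
Reagents that add atoms: chlorotrimethylsilane, C[Si](C)(C)Cl
Why: Kinetic γ-deprotonation of the β-silyloxy enoate and O-silylation of the dienolate, the established second stage for 1-alkoxy-1,3-bis(silyloxy)dienes including 4-aryloxy members; the aryloxy group should take the less hindered position cis to the silyloxy group (1Z), and fast deprotonation at −78 °C with prompt silylation should spare the coumarin.

Step 8
Reactants: 12 prop-2-ynoic acid
Product: 13 S-ethyl prop-2-ynethioate
Conditions: EtSH, DCC, CH2Cl2, −20 → 0 °C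
Reagents that add atoms: ethanethiol, CCS
Why: Carbodiimide-mediated thioesterification without amine catalyst; low temperature and the absence of base suppress thia-Michael addition of the thiol to the ynoate.

Step 9
Reactants: 11 5-{[(1Z,3Z)-4-methoxy-2,4-bis(trimethylsilyloxy)buta-1,3-dien-1-yl]oxy}-6,7-dimethoxy-2H-chromen-2-one; 13 S-ethyl prop-2-ynethioate
Product: 15 S-ethyl 5-[(6,7-dimethoxy-2-oxo-2H-chromen-5-yl)oxy]-2,4-dihydroxybenzenecarbothioate, via cyclohexa-1,4-diene cycloadduct 14 (not isolated)
Conditions: toluene, 20 → 60 °C; then 1 M HCl, THF, 20 °C
Reagents that add atoms: none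
Why: Diene 11 and acyl-activated alkyne 13 should combine in a concerted, asynchronous, normal-demand [4+2] cycloaddition, with bonding most advanced between the aryloxy-bearing diene terminus (future C6) and the unsubstituted alkyne carbon (future C5) while C8a–C4a closes in the same event. The closest known reaction type is the Diels–Alder reaction of 1-alkoxy-1,3-bis(silyloxy)buta-1,3-dienes with acetylenic esters and acid aromatisation to 2,4-dihydroxybenzoates, which includes 4-aryloxy dienes as a diaryl ether synthesis; only the thioester activating group and the coumarinyl residue are new here. Ring A closes as a six-membered carbocycle in one suprafacial 4π + 2π step, giving cyclohexa-1,4-diene 14. The two stereocentres of 14 (C6 and C8a) are transient and vanish on aromatisation, so no stereocontrol is needed; the 1Z geometry places the aryloxy group on the outside, so the s-cis diene is accessible. Acid then hydrolyses the mixed silyl methyl ketal at C8a with loss of methanol, the unveiled ketone enolises by shift of the C6 hydrogen, and the remaining silyl ether is cleaved, giving 15. The selectivity that matters is regiochemical: the two oxygens on the ketene acetal carbon and the C7 silyloxy group together outweigh the single aryloxy donor, so the thioester lands on C4a next to the C8a hydroxyl. Because C8a carries no hydrogen and C6 carries one, loss of methanol is the only path to an arene and the aryloxy group cannot be expelled. The C3–C4 bond of ring D is a benzo-fused, lactone-conjugated alkene and a far poorer dienophile than the ynoate, so it should not compete.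

Step 10
Reactants: 15 S-ethyl 5-[(6,7-dimethoxy-2-oxo-2H-chromen-5-yl)oxy]-2,4-dihydroxybenzenecarbothioate
Product: 16 5-[(6,7-dimethoxy-2-oxo-2H-chromen-5-yl)oxy]-2,4-dihydroxybenzaldehyde
Conditions: Et3SiH, 10% Pd/C, acetone, rt
Reagents that add atoms: none
Why: Fukuyama reduction: insertion of palladium into the C–S bond, hydride transfer from Et3SiH and reductive elimination should give the aldehyde; no hydride reagent is present, so the ring D lactone is not attacked.

Step 11
Reactants: 16 5-[(6,7-dimethoxy-2-oxo-2H-chromen-5-yl)oxy]-2,4-dihydroxybenzaldehyde
Product: 19 5-[(7-hydroxy-2-oxo-2H-chromen-6-yl)oxy]-6,7-dimethoxy-2H-chromen-2-one, via (E)-cinnamate 17 (not isolated), via (Z)-cinnamate 18 (not isolated)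
Conditions: Ph3P=CHCO2Et, PhNEt2, reflux
Reagents that add atoms: ethyl (triphenylphosphoranylidene)acetate, CCOC(=O)C=P(c1ccccc1)(c1ccccc1)c1ccccc1
Why: Wittig olefination followed by thermal E to Z isomerisation and lactonisation, the classical conversion of salicylaldehydes to coumarins; only the hydroxyl ortho to the new acrylate can close ring C, so the C7 hydroxyl stays free.

Step 12
Reactants: 19 5-[(7-hydroxy-2-oxo-2H-chromen-6-yl)oxy]-6,7-dimethoxy-2H-chromen-2-one
Product: 20 6,7-dihydroxy-5-[(7-hydroxy-2-oxo-2H-chromen-6-yl)oxy]-2H-chromen-2-one
Conditions: BBr3, CH2Cl2, −78 °C → rt; then MeOH/H2O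
Reagents that add atoms: none
Why: Lewis acid demethylation of aryl methyl ethers; boron coordinates each methoxy oxygen and bromide removes the methyl group by SN2, while the lactones and the diaryl ether are stable, and hydrolysis of the aryl borates should release the catechol.

## Compound list

1 | 2-hydroxy-3,4-dimethoxybenzaldehyde | COc1ccc(C=O)c(O)c1OC | starting material
2 | 3,4-dimethoxy-2-(propan-2-yloxy)benzaldehyde | COc1ccc(C=O)c(OC(C)C)c1OC | intermediate
3 | {[3,4-dimethoxy-2-(propan-2-yloxy)phenyl]methylidene}propanedioic acid | COc1ccc(C=C(C(=O)O)C(=O)O)c(OC(C)C)c1OC | intermediate (not isolated)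
4 | (2E)-3-[3,4-dimethoxy-2-(propan-2-yloxy)phenyl]prop-2-enoic acid | COc1ccc(/C=C/C(=O)O)c(OC(C)C)c1OC | intermediate
5 | (2Z)-3-[3,4-dimethoxy-2-(propan-2-yloxy)phenyl]prop-2-enoic acid | COc1ccc(/C=C\C(=O)O)c(OC(C)C)c1OC | intermediate (not isolated)
6 | 6,7-dimethoxy-5-(propan-2-yloxy)-2H-chromen-2-one | COc1cc2oc(=O)ccc2c(OC(C)C)c1OC | intermediate
7 | 5-hydroxy-6,7-dimethoxy-2H-chromen-2-one | COc1cc2oc(=O)ccc2c(O)c1OC | intermediate
8 | methyl 4-chloro-3-oxobutanoate | COC(=O)CC(=O)CCl | starting material
9 | methyl 4-[(6,7-dimethoxy-2-oxo-2H-chromen-5-yl)oxy]-3-oxobutanoate | COC(=O)CC(=O)COc1c(OC)c(OC)cc2oc(=O)ccc12 | intermediate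
10 | methyl (2Z)-4-[(6,7-dimethoxy-2-oxo-2H-chromen-5-yl)oxy]-3-[(trimethylsilyl)oxy]but-2-enoate | COC(=O)/C=C(\O[Si](C)(C)C)COc1c(OC)c(OC)cc2oc(=O)ccc12 | intermediate
11 | 5-{[(1Z,3Z)-4-methoxy-2,4-bis(trimethylsilyloxy)buta-1,3-dien-1-yl]oxy}-6,7-dimethoxy-2H-chromen-2-one | COc1cc2oc(=O)ccc2c(O/C=C(\O[Si](C)(C)C)/C=C(/OC)O[Si](C)(C)C)c1OC | intermediate
12 | prop-2-ynoic acid (propiolic acid) | C#CC(=O)O | starting material
13 | S-ethyl prop-2-ynethioate | C#CC(=O)SCC | intermediate
14 | S-ethyl 3-[(6,7-dimethoxy-2-oxo-2H-chromen-5-yl)oxy]-6-methoxy-4,6-bis[(trimethylsilyl)oxy]cyclohexa-1,4-diene-1-carbothioate (racemic; 3-aryloxy and 6-methoxy cis) | CCSC(=O)C1=C[C@H](Oc2c(OC)c(OC)cc3oc(=O)ccc23)C(O[Si](C)(C)C)=C[C@@]1(OC)O[Si](C)(C)C | intermediate (not isolated)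
15 | S-ethyl 5-[(6,7-dimethoxy-2-oxo-2H-chromen-5-yl)oxy]-2,4-dihydroxybenzenecarbothioate | CCSC(=O)c1cc(Oc2c(OC)c(OC)cc3oc(=O)ccc23)c(O)cc1O | intermediate
16 | 5-[(6,7-dimethoxy-2-oxo-2H-chromen-5-yl)oxy]-2,4-dihydroxybenzaldehyde | O=Cc1cc(Oc2c(OC)c(OC)cc3oc(=O)ccc23)c(O)cc1O | intermediate
17 | ethyl (2E)-3-{5-[(6,7-dimethoxy-2-oxo-2H-chromen-5-yl)oxy]-2,4-dihydroxyphenyl}prop-2-enoate | CCOC(=O)/C=C/c1cc(Oc2c(OC)c(OC)cc3oc(=O)ccc23)c(O)cc1O | intermediate (not isolated)
18 | ethyl (2Z)-3-{5-[(6,7-dimethoxy-2-oxo-2H-chromen-5-yl)oxy]-2,4-dihydroxyphenyl}prop-2-enoate | CCOC(=O)/C=C\c1cc(Oc2c(OC)c(OC)cc3oc(=O)ccc23)c(O)cc1O | intermediate (not isolated)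
19 | 5-[(7-hydroxy-2-oxo-2H-chromen-6-yl)oxy]-6,7-dimethoxy-2H-chromen-2-one | COc1cc2oc(=O)ccc2c(Oc2cc3ccc(=O)oc3cc2O)c1OC | intermediate
20 | 6,7-dihydroxy-5-[(7-hydroxy-2-oxo-2H-chromen-6-yl)oxy]-2H-chromen-2-one | O=c1ccc2cc(Oc3c(O)c(O)cc4oc(=O)ccc34)c(O)cc2o1 | target

## Step count and least certain steps

Total: 12 steps. Longest linear sequence: 11 steps (steps 1–7 and 9–12); step 8 is a one-step branch.

**Step 9 (key step).** The cycloaddition of the mono-activated alkyne onto a diene whose nucleophilic terminus is substituted may be slow. Protodesilylation of the diene, conjugate-addition oligomerisation of 13, or addition of the diene terminus to the nearby C4 of ring D could then outrun ring formation, and some reversed regiochemistry is possible. Fallback: starting from 11, an alkene surrogate for the alkyne would be used, S-ethyl 2-chloroprop-2-enethioate F1, made from 2-chloroprop-2-enoic acid in the manner of step 8. α-Haloacrylates are established propiolate equivalents toward oxygenated dienes and are usually more reactive. The cycloaddition would give S-ethyl 1-chloro-5-[(6,7-dimethoxy-2-oxo-2H-chromen-5-yl)oxy]-2-methoxy-2,4-bis[(trimethylsilyl)oxy]cyclohex-3-ene-1-carbothioate F2. DBU would then remove HCl, and aqueous acid would remove methanol and the silyl groups, returning to the route at 15.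

**Step 3.** The oxidative ring closure may be inefficient because the carbon to be oxygenated is para only to the twisted central methoxy group. Photo-oxidative degradation of the electron-rich arene, or ipso attack at the alkoxy-bearing carbon, could take over and the reaction could stall at 5. Fallback: starting from 2, the aldehyde would be masked in situ as its lithium α-amino alkoxide with LiN(Me)CH2CH2NMe2 and lithiated ortho to the masked formyl group with n-BuLi. Trapping with B(OMe)3 and oxidation with H2O2 would give 6-hydroxy-3,4-dimethoxy-2-(propan-2-yloxy)benzaldehyde F3. Wittig lactonisation of this (Ph3P=CHCO2Et, PhNEt2, reflux) comes back to the route at 6.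

**Step 7.** The amide base or the lithium dienolate may attack the coumarin, by 1,4-addition at C4 (including intramolecular addition across the peri position) or by lactone opening, and some C-silylation may occur. Fallback: starting from 9, the anion chemistry would be replaced by soft enolisation, a double O-silylation with TMSOTf and Et3N (2.2 equiv each, ether, 0 °C). This omits 10 and the amide base, returns to the route at 11 and makes no new compound (F0).

**Step 5.** O-alkylation of the hindered, delocalised phenoxide by the enolised chloroketone may be slow, so that self-condensation of 8 dominates. Fallback: starting from 7, alkylation with commercial methyl (2E)-4-bromo-3-methoxybut-2-enoate (K2CO3, acetone, reflux) is a clean allylic SN2 and would give methyl (2E)-4-[(6,7-dimethoxy-2-oxo-2H-chromen-5-yl)oxy]-3-methoxybut-2-enoate F4. Hydrolysis of the enol ether with dilute HCl in THF returns to the route at 9.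

**Step 10.** Palladium hydride may transfer-hydrogenate the C3–C4 bond of ring D or over-reduce the aldehyde, fed by dehydrogenative silylation of the free phenols. Fallback: starting from 15, the thioester would be saponified with aqueous NaOH; acidification re-closes ring D and would give 5-[(6,7-dimethoxy-2-oxo-2H-chromen-5-yl)oxy]-2,4-dihydroxybenzoic acid F5. Thermal protodecarboxylation of this β-resorcylic acid would give 5-(2,4-dihydroxyphenoxy)-6,7-dimethoxy-2H-chromen-2-one F6. Vilsmeier–Haack formylation (POCl3, DMF, MeCN) at the position ortho to one hydroxyl and para to the other returns to the route at 16.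

## Further compounds

F1 | step 9 | S-ethyl 2-chloroprop-2-enethioate | C=C(Cl)C(=O)SCC
F2 | step 9 | S-ethyl 1-chloro-5-[(6,7-dimethoxy-2-oxo-2H-chromen-5-yl)oxy]-2-methoxy-2,4-bis[(trimethylsilyl)oxy]cyclohex-3-ene-1-carbothioate (mixture of diastereomers) | CCSC(=O)C1(Cl)CC(Oc2c(OC)c(OC)cc3oc(=O)ccc23)C(O[Si](C)(C)C)=CC1(OC)O[Si](C)(C)C
F3 | step 3 | 6-hydroxy-3,4-dimethoxy-2-(propan-2-yloxy)benzaldehyde | COc1cc(O)c(C=O)c(OC(C)C)c1OC
F0 | step 7 | none | none
F4 | step 5 | methyl (2E)-4-[(6,7-dimethoxy-2-oxo-2H-chromen-5-yl)oxy]-3-methoxybut-2-enoate | COC(=O)/C=C(/OC)COc1c(OC)c(OC)cc2oc(=O)ccc12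
F5 | step 10 | 5-[(6,7-dimethoxy-2-oxo-2H-chromen-5-yl)oxy]-2,4-dihydroxybenzoic acid | OC(=O)c1cc(Oc2c(OC)c(OC)cc3oc(=O)ccc23)c(O)cc1O
F6 | step 10 | 5-(2,4-dihydroxyphenoxy)-6,7-dimethoxy-2H-chromen-2-one | COc1cc2oc(=O)ccc2c(Oc2ccc(O)cc2O)c1OC
A1 | alternative 1 | (2E)-3-{2-[5-[(1E)-2-carboxyethenyl]-2-methoxyphenoxy]-3,4-dimethoxyphenyl}prop-2-enoic acid | COc1ccc(/C=C/C(=O)O)cc1Oc1c(OC)c(OC)ccc1/C=C/C(=O)O
A2 | alternative 1 | 6,7-dimethoxy-5-[(7-methoxy-2-oxo-2H-chromen-6-yl)oxy]-2H-chromen-2-one | COc1cc2oc(=O)ccc2cc1Oc1c(OC)c(OC)cc2oc(=O)ccc12
A3 | alternative 2 | ethyl 5-[(6,7-dimethoxy-2-oxo-2H-chromen-5-yl)oxy]-6-methyl-2-oxo-2H-pyran-3-carboxylate | CCOC(=O)c1cc(Oc2c(OC)c(OC)cc3oc(=O)ccc23)c(C)oc1=O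
A4 | alternative 2 | ethyl 5-[(6,7-dimethoxy-2-oxo-2H-chromen-5-yl)oxy]-2,4-dihydroxybenzoate | CCOC(=O)c1cc(Oc2c(OC)c(OC)cc3oc(=O)ccc23)c(O)cc1O
A5 | alternative 3 | 6-hydroxy-7-methoxy-2H-chromen-2-one | COc1cc2oc(=O)ccc2cc1O
A6 | alternative 3 | diethyl {[(7-methoxy-2-oxo-2H-chromen-6-yl)oxy](methanesulfonyl)methylidene}propanedioate | CCOC(=O)C(C(=O)OCC)=C(Oc1cc2ccc(=O)oc2cc1OC)S(C)(=O)=O
A7 | alternative 3 | (1Z)-1-methoxy-2-[(trimethylsilyl)oxy]prop-1-ene | CO/C=C(\O[Si](C)(C)C)C
A8 | alternative 3 | ethyl 4,6-dihydroxy-3-methoxy-2-[(7-methoxy-2-oxo-2H-chromen-6-yl)oxy]benzoate | CCOC(=O)c1c(O)cc(O)c(OC)c1Oc1cc2ccc(=O)oc2cc1OC
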